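The route rests on cutting the C12–C13 bond of the ring C/D bicyclo[3.2.1]octane and reconnecting C12 to C16. This leads back to a ring C/D isomer with a methyl-bearing bridgehead C16 and an exo sulfonate on C13. Ionising that sulfonate in water returns C12 to C13, re-forms rings C and D and puts the hydroxyl on the exo face of the tertiary C16 cation, so one operation sets C13 and C16. The feature used is the exo 16-hydroxy-16-methyl group beside the hydrogen-bearing bridgehead C13. The precursor comes from gibberellic acid, whose 13-hydroxyl drives the forward shift, and carries benzyl esters and a benzyl carbonate for a neutral final hydrogenolysis.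

Key step: step 14

Remark: gibberellin atom numbers are kept for every compound, also after the skeletal shift. Exo is the face of the two-carbon bridge syn to the one-carbon bridge, and α is the face of ring A that carries C19. C20 of compound 13 forms as an epimer mixture that is left open in its SMILES, because the centre is destroyed in step 8.

Step 1
Reactants: 1 gibberellic acid; 2 benzyl bromide
Product: 3 gibberellic acid benzyl ester (C7 benzyl ester)
Conditions: BnBr, KHCO3, DMF, rt
Reagents that add atoms: benzyl bromide, BrCc1ccccc1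
Why: SN2 alkylation of the C7 carboxylate under bicarbonate is mild enough for the base-sensitive ring A lactone and leaves both hydroxyls free, and the benzyl ester can be removed at the end without acid or base (carboxylate O-alkylation).

Step 2
Reactants: 3 gibberellic acid benzyl ester
Product: 4 7-benzyl ester of 3β,13-dihydroxy-20-norgibberella-1(10),16-diene-7,19-dioic acid (free C19 acid)
Conditions: Pd(PPh3)4 (5 mol %), NaBH4, THF, 0 °C to rt; aq. citric acid work-up
Reagents that add atoms: none
Why: Zerovalent palladium ionises only the tertiary allylic C10–O bond of the lactone (a free allylic hydroxyl is no leaving group) and borohydride hands hydride to the less hindered allyl terminus C2, so this palladium-catalysed allylic hydrogenolysis should give the C1=C10 alkene and the free C19 acid while C10 loses its stereocentre and no new one is made.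

Step 3
Reactants: 4 1(10),16-diene 19-acid 7-benzyl ester; 5 triethylsilyl trifluoromethanesulfonate
Product: 6 3β,13-bis(triethylsilyloxy) 19-triethylsilyl ester of 4
Conditions: Et3SiOTf (3.5 equiv), 2,6-lutidine, CH2Cl2, −78 to 0 °C; non-aqueous work-up
Reagents that add atoms: triethylsilyl trifluoromethanesulfonate, CC[Si](CC)(CC)OS(=O)(=O)C(F)(F)F
Why: Silyl triflate and 2,6-lutidine silylate the hindered 3β-hydroxyl, the tertiary bridgehead 13-hydroxyl and the carboxylic acid in one pass (silyl ether and silyl ester formation), the ethers being needed against oxalyl chloride and base and the silyl ester serving as the activated form of C19.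

Step 4
Reactants: 6 tris(triethylsilyl) compound; 7 trimethylsilyldiazomethane
Product: 9 C19 diazomethyl ketone (3β,13-bis(triethylsilyloxy), 7-benzyl ester, 1(10),16-diene), via C19 acid chloride 8 (not isolated)
Conditions: (COCl)2, DMF (cat.), CH2Cl2, 0 °C to rt; evaporate; Me3SiCHN2 (3 equiv), MeCN/THF, 0 °C to rt
Reagents that add atoms: trimethylsilyldiazomethane, C[Si](C)(C)C=[N+]=[N-]
Why: The chloroiminium salt from oxalyl chloride and DMF turns the silyl ester into the acid chloride without liberating HCl, and C-acylation of trimethylsilyldiazomethane followed by loss of the silyl group as its chloride gives the diazoketone whose diazo carbon is the future C20 (diazoketone synthesis of the Arndt–Eistert type).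

Step 5
Reactants: 9 C19 diazomethyl ketone
Product: 10 cyclopropyl ketone (C20 bonded to C19, C10 and C1; cyclopropane C1–C10–C20 on the α face)
Conditions: Cu(acac)2 (10 mol %), ClCH2CH2Cl, 80 °C, slow addition
Reagents that add atoms: none
Why: Copper-carbenoid cyclopropanation of the trisubstituted C1=C10 alkene is intramolecular and five-ring forming, and because the C19 tether is axial on the α face the carbenoid carbon can only reach the α face, which sets C10 with C20 cis to C19 and makes C1 and C20 the cis-fused cyclopropane centres.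

Step 6
Reactants: 10 cyclopropyl ketone
Product: 11 19-ketone with the C4–C19–C20–C10 bridge (cyclopentanone), C1 a methylene
Conditions: SmI2 (2.5 equiv), THF/DMPU, MeOH (2 equiv), −78 to 0 °C
Reagents that add atoms: none
Why: Single-electron reduction to the ketyl and cyclopropylcarbinyl radical opening break the C20–C1 bond, the one that lies outside the five-membered ketone ring and overlaps with the carbonyl π system, so this reductive cyclopropyl ketone cleavage leaves C20 on C10 and returns C1 as a methylene without touching esters, silyl ethers or the 16-ene.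

Step 7
Reactants: 11 19,20-cyclopentanone; 12 3-phenyl-2-(phenylsulfonyl)oxaziridine
Product: 13 20-hydroxy-19-ketone (C20 epimers)
Conditions: NaN(SiMe3)2 (1.1 equiv), THF, −78 °C; oxaziridine (1.3 equiv), −78 °C; AcOH quench
Reagents that add atoms: 3-phenyl-2-(phenylsulfonyl)oxaziridine, O=S(=O)(c1ccccc1)N1OC1c1ccccc1
Why: C4 is quaternary, so the ketone enolises only towards C20 and electrophilic oxygen transfer from the N-sulfonyloxaziridine to the sodium enolate (enolate hydroxylation) places a hydroxyl there, its configuration being irrelevant, while the 16-ene, which ozone or peracid would attack, is untouched.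

Step 8
Reactants: 13 20-hydroxy-19-ketone; 14 sodium periodate; 15 sodium chlorite
Product: 17 3β,13-bis(triethylsilyloxy)gibberell-16-ene-7,19,20-trioic acid 7-benzyl ester, via 20-oxo 19-acid 16 (not isolated)
Conditions: NaIO4, THF/H2O, rt; then NaClO2, NaH2PO4, 2-methyl-2-butene, t-BuOH/H2O, rt
Reagents that add atoms: sodium periodate, [Na+].[O-]I(=O)(=O)=O; sodium chlorite, [Na+].[O-]Cl=O
Why: Periodate cleaves the α-hydroxy ketone between C19 and C20 to the C19 acid and the C20 aldehyde, and Pinnick oxidation with a chlorine scavenger takes the aldehyde, which equilibrates with its lactol, to the acid without oxidising the alkene or the silyl ethers (glycol-type cleavage followed by chlorite oxidation).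

Step 9
Reactants: 17 19,20-diacid 7-benzyl ester; 2 benzyl bromide
Product: 18 tribenzyl 3β,13-bis(triethylsilyloxy)gibberell-16-ene-7,19,20-trioate
Conditions: BnBr, Cs2CO3, DMF, rt
Reagents that add atoms: benzyl bromide, BrCc1ccccc1
Why: O-Alkylation of the caesium carboxylates is an SN2 reaction at the benzyl carbon and is therefore indifferent to the neopentyl surroundings of C19 and C20, giving three esters that all fall to one hydrogenolysis.

Step 10
Reactants: 18 tribenzyl bis(silyl ether)
Product: 20 ring C/D-rearranged tribenzyl ester with 3β-hydroxyl, C13 ketone, C12 bonded to C16 and a methyl on bridgehead C16, via desilylated 3β,13-diol 19 (not isolated)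
Conditions: CF3CO2H/CH2Cl2 (1:2), H2O (5 equiv), 0 °C to rt
Reagents that add atoms: none
Why: Aqueous acid first removes both silyl ethers and then protonates the 16-ene at C17, whereupon the C12–C13 bond migrates to the tertiary C16 cation with the 13-hydroxyl lone pair driving formation of the ketone (Wagner–Meerwein shift of semipinacol type, as in the acid isomerisation of 13-hydroxykaur-16-enes), and C16 becomes a methyl-bearing bridgehead whose configuration is dictated by the cage.

Step 11
Reactants: 20 rearranged 3β-hydroxy 13-ketone; 21 benzyl chloroformate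
Product: 22 3-O-benzyloxycarbonyl derivative of 20
Conditions: CbzCl, pyridine, DMAP, CH2Cl2, 0 °C to rt
Reagents that add atoms: benzyl chloroformate, O=C(Cl)OCc1ccccc1
Why: The 3β-hydroxyl is now the only hydroxyl, so DMAP-catalysed acylation with the chloroformate gives a benzyl carbonate without alkoxide formation (no retro-aldol at C3–C4), a group stable to the next three steps and cleaved by hydrogenolysis.

Step 12
Reactants: 22 3-O-benzyloxycarbonyl 13-ketone
Product: 23 13-exo-alcohol of the rearranged skeleton
Conditions: [(Ph4C4CO)2H]Ru2(CO)4(μ-H) (2 mol %), i-PrOH/toluene (1:1), 90 °C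
Reagents that add atoms: none
Why: Ruthenium-catalysed transfer hydrogenation from propan-2-ol is reversible, so the C13 epimers equilibrate through the ketone and the exo alcohol, whose hydroxyl avoids the axial C11 hydrogen beneath the endo face, should predominate under this thermodynamic control, esters and carbonate being inert to the neutral catalyst.

Step 13
Reactants: 23 13-exo-alcohol; 24 methanesulfonyl chloride
Product: 25 13-exo-mesylate (key-step precursor)
Conditions: MsCl, Et3N, CH2Cl2, −20 to 0 °C; cold aqueous work-up, used crude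
Reagents that add atoms: methanesulfonyl chloride, CS(=O)(=O)Cl
Why: Sulfonylation through sulfene tolerates the neopentyl position and retains the exo C–O configuration since the C–O bond is not touched (alcohol mesylation); the product is kept cold and used crude because its ionisation is anchimerically assisted.

Step 14
Reactants: 25 13-exo-mesylate; 26 water
Product: 27 tribenzyl ester 3-O-benzyl carbonate of the target (key-step product)
Conditions: 1,4-dioxane/H2O (3:2), 2,6-lutidine (3 equiv), rt to 40 °C
Reagents that add atoms: water, O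
Why: Ionisation of the exo C13–O bond is assisted by the antiperiplanar C16–C12 σ bond, so C12 moves to C13 with inversion while the charge passes to the tertiary C16, a Wagner–Meerwein 1,2-alkyl shift of the kind known for exo sulfonates of bicyclo[3.2.1]octanes and for the beyeranyl to kauranyl change. Ring C of the target (C8–C9–C11–C12–C13–C14) is closed by this intramolecular 1,2-shift through a three-centre bridged transition state, not by an external nucleophile, and ring D re-forms around it. C13 is set by the backside entry of C12 opposite the leaving group, and C16 by water adding anti to the just-migrated C12, that is on the exo face syn to the C14 bridge, which places the hydroxyl exo and the methyl endo. The step needs C12 and not C15 or the methyl to migrate, which the exo geometry secures because C15 is gauche to the leaving group and its shift would create a cyclobutane. It also needs capture by water to outrun proton loss, which the water-rich medium favours, the gain from a secondary to a tertiary cation making the shift downhill. 2,6-Lutidine takes up the acid so that the tertiary alcohol, the benzyl esters and the carbonate survive.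

Step 15
Reactants: 27 tribenzyl ester 3-O-benzyl carbonate
Product: 28 target triacid (CNP0183110.3)
Conditions: H2 (1 atm), Pd/C (10 wt % palladium on carbon), EtOAc/MeOH, rt
Reagents that add atoms: none
Why: Hydrogenolysis cleaves the three benzylic C–O bonds and the benzyl carbonate (which then loses carbon dioxide) under neutral conditions, so no hindered ester has to be saponified, the β-hydroxy ester cannot epimerise at C3 by retro-aldol and the tertiary alcohol is not exposed to acid (catalytic hydrogenolysis).

Compound list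
1 | gibberellic acid | C[C@]1(C(=O)O5)[C@H]2[C@H](C(=O)O)[C@@]34C[C@@](O)(CC[C@H]3[C@]25C=C[C@@H]1O)C(=C)C4 | starting material
2 | benzyl bromide | BrCc1ccccc1 | starting material
3 | gibberellic acid benzyl ester (C7 ester; lactone, 1-ene, 3β-OH, 13-OH, 16-ene intact) | C[C@]1(C(=O)O5)[C@H]2[C@H](C(=O)OCc6ccccc6)[C@@]34C[C@@](O)(CC[C@H]3[C@]25C=C[C@@H]1O)C(=C)C4 | intermediate
4 | 7-benzyl ester of 3β,13-dihydroxy-20-norgibberella-1(10),16-diene-7,19-dioic acid | C[C@]1(C(=O)O)[C@H]2[C@H](C(=O)OCc5ccccc5)[C@@]34C[C@@](O)(CC[C@H]3C2=CC[C@@H]1O)C(=C)C4 | intermediate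
5 | triethylsilyl trifluoromethanesulfonate | CC[Si](CC)(CC)OS(=O)(=O)C(F)(F)F | starting material
6 | 3β,13-bis(triethylsilyloxy) 19-triethylsilyl ester of 4 | C[C@]1(C(=O)O[Si](CC)(CC)CC)[C@H]2[C@H](C(=O)OCc5ccccc5)[C@@]34C[C@@](O[Si](CC)(CC)CC)(CC[C@H]3C2=CC[C@@H]1O[Si](CC)(CC)CC)C(=C)C4 | intermediate
7 | trimethylsilyldiazomethane | C[Si](C)(C)C=[N+]=[N-] | starting material
8 | C19 acid chloride (not isolated) | C[C@]1(C(=O)Cl)[C@H]2[C@H](C(=O)OCc5ccccc5)[C@@]34C[C@@](O[Si](CC)(CC)CC)(CC[C@H]3C2=CC[C@@H]1O[Si](CC)(CC)CC)C(=C)C4 | intermediate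
9 | C19 diazomethyl ketone | C[C@]1(C(=O)C=[N+]=[N-])[C@H]2[C@H](C(=O)OCc5ccccc5)[C@@]34C[C@@](O[Si](CC)(CC)CC)(CC[C@H]3C2=CC[C@@H]1O[Si](CC)(CC)CC)C(=C)C4 | intermediate
10 | cyclopropyl ketone (C1–C10–C20 cyclopropane on the α face, C19 ketone) | C[C@]1(C(=O)[C@H]56)[C@H]2[C@H](C(=O)OCc7ccccc7)[C@@]34C[C@@](O[Si](CC)(CC)CC)(CC[C@H]3[C@]25[C@@H]6C[C@@H]1O[Si](CC)(CC)CC)C(=C)C4 | intermediate
11 | 19-ketone with C4–C19–C20–C10 bridge | C[C@]1(C(=O)C5)[C@H]2[C@H](C(=O)OCc6ccccc6)[C@@]34C[C@@](O[Si](CC)(CC)CC)(CC[C@H]3[C@]25CC[C@@H]1O[Si](CC)(CC)CC)C(=C)C4 | intermediate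
12 | 3-phenyl-2-(phenylsulfonyl)oxaziridine (racemic) | O=S(=O)(c1ccccc1)N1OC1c1ccccc1 | starting material
13 | 20-hydroxy-19-ketone (C20 epimers) | C[C@]1(C(=O)C5O)[C@H]2[C@H](C(=O)OCc6ccccc6)[C@@]34C[C@@](O[Si](CC)(CC)CC)(CC[C@H]3[C@]25CC[C@@H]1O[Si](CC)(CC)CC)C(=C)C4 | intermediate
14 | sodium periodate | [Na+].[O-]I(=O)(=O)=O | starting material
15 | sodium chlorite | [Na+].[O-]Cl=O | starting material
16 | 20-oxo 19-acid 7-benzyl ester (not isolated) | C[C@]1(C(=O)O)[C@H]2[C@H](C(=O)OCc5ccccc5)[C@@]34C[C@@](O[Si](CC)(CC)CC)(CC[C@H]3[C@]2(C=O)CC[C@@H]1O[Si](CC)(CC)CC)C(=C)C4 | intermediate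
17 | 3β,13-bis(triethylsilyloxy)gibberell-16-ene-7,19,20-trioic acid 7-benzyl ester | C[C@]1(C(=O)O)[C@H]2[C@H](C(=O)OCc5ccccc5)[C@@]34C[C@@](O[Si](CC)(CC)CC)(CC[C@H]3[C@]2(C(=O)O)CC[C@@H]1O[Si](CC)(CC)CC)C(=C)C4 | intermediate
18 | tribenzyl 3β,13-bis(triethylsilyloxy)gibberell-16-ene-7,19,20-trioate | C[C@]1(C(=O)OCc5ccccc5)[C@H]2[C@H](C(=O)OCc5ccccc5)[C@@]34C[C@@](O[Si](CC)(CC)CC)(CC[C@H]3[C@]2(C(=O)OCc5ccccc5)CC[C@@H]1O[Si](CC)(CC)CC)C(=C)C4 | intermediate
19 | tribenzyl 3β,13-dihydroxygibberell-16-ene-7,19,20-trioate (not isolated) | C[C@]1(C(=O)OCc5ccccc5)[C@H]2[C@H](C(=O)OCc5ccccc5)[C@@]34C[C@@](O)(CC[C@H]3[C@]2(C(=O)OCc5ccccc5)CC[C@@H]1O)C(=C)C4 | intermediate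
20 | rearranged tribenzyl ester: 3β-OH, C13 ketone, C12 on C16, methyl on bridgehead C16 | C[C@]1(C(=O)OCc5ccccc5)[C@H]2[C@H](C(=O)OCc5ccccc5)[C@@]34CC(=O)[C@@](C)(CC[C@H]3[C@]2(C(=O)OCc5ccccc5)CC[C@@H]1O)C4 | intermediate
21 | benzyl chloroformate | O=C(Cl)OCc1ccccc1 | starting material
22 | 3-O-benzyloxycarbonyl derivative of 20 | C[C@]1(C(=O)OCc5ccccc5)[C@H]2[C@H](C(=O)OCc5ccccc5)[C@@]34CC(=O)[C@@](C)(CC[C@H]3[C@]2(C(=O)OCc5ccccc5)CC[C@@H]1OC(=O)OCc5ccccc5)C4 | intermediate
23 | 13-exo-alcohol | C[C@]1(C(=O)OCc5ccccc5)[C@H]2[C@H](C(=O)OCc5ccccc5)[C@@]34C[C@H](O)[C@@](C)(CC[C@H]3[C@]2(C(=O)OCc5ccccc5)CC[C@@H]1OC(=O)OCc5ccccc5)C4 | intermediate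
24 | methanesulfonyl chloride | CS(=O)(=O)Cl | starting material
25 | 13-exo-mesylate (key-step precursor) | C[C@]1(C(=O)OCc5ccccc5)[C@H]2[C@H](C(=O)OCc5ccccc5)[C@@]34C[C@H](OS(C)(=O)=O)[C@@](C)(CC[C@H]3[C@]2(C(=O)OCc5ccccc5)CC[C@@H]1OC(=O)OCc5ccccc5)C4 | intermediate
26 | water | O | starting material
27 | tribenzyl ester 3-O-benzyl carbonate of the target (16-exo-OH, 16-endo-methyl, C13–H) | C[C@]1(C(=O)OCc5ccccc5)[C@H]2[C@H](C(=O)OCc5ccccc5)[C@@]34C[C@@H](CC[C@H]3[C@]2(C(=O)OCc5ccccc5)CC[C@@H]1OC(=O)OCc5ccccc5)[C@](C)(O)C4 | intermediate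
28 | target triacid CNP0183110.3 | C[C@]1(C(=O)O)[C@H]2[C@H](C(=O)O)[C@@]34C[C@@H](CC[C@H]3[C@]2(C(=O)O)CC[C@@H]1O)[C@](C)(O)C4 | target

Total step count: 15. Longest linear sequence: 15 steps from gibberellic acid.

Steps most likely to fail

Step 14. The bridged cation may lose a proton to give the 16-ene or 15-ene faster than it captures water, or leak through a hydride shift. Fallback, from 25 back to 27: ionise the mesylate in a non-nucleophilic medium (2,6-lutidine, (CF3)2CHOH, 40 °C) so that the same shift ends in elimination. This should give the exocyclic 16(17)-alkene F1 and the endocyclic 15-alkene F2. Hydrate the mixture by hydrogen-atom-transfer (Mukaiyama hydration: Co(acac)2, PhSiH3, O2, THF, rt). Both alkenes give the same tertiary C16 radical, which takes up oxygen on the open exo face and converges on 27.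

Step 12. The hindered ketone may be reduced slowly, or the equilibrium may not lie far enough on the exo side, leaving much endo alcohol. Fallback, from 22 back to 27: reduce kinetically with NaBH4 (MeOH/THF, 0 °C), where hydride enters from the exo face and gives the 13-endo-alcohol F3. Convert it with Tf2O/pyridine (−20 °C) into the 13-endo-triflate F4. Let this much better leaving group ionise without assistance in dioxane/H2O with 2,6-lutidine. As with endo-norbornyl sulfonates, the secondary C13 cation should then undergo the same C12 shift and exo capture by water, giving 27.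

Step 2. Hydride may be delivered to the wrong allyl terminus (C10), or the allylpalladium intermediate may eliminate to dienes before it is reduced. Fallback, from 1 back to 4:
- Cleave the allylic lactone of the free acid by dissolving metal (Li, NH3/THF, −78 °C, NH4Cl), where the C7 carboxylate is inert, to give the 1(10),16-diene 7,19-diacid F5.
- Differentiate the acids by iodolactonisation (I2, NaHCO3), which re-closes the 19,10-lactone as the 1β-iodo lactone 7-acid F6.
- Esterify C7 (BnBr, KHCO3, DMF) to the iodo lactone benzyl ester F7.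
- Reopen by reductive elimination (Zn, AcOH) to reach 4.

Further compounds
F1 | step 14 | tribenzyl 3β-benzyloxycarbonyloxygibberell-16-ene-7,19,20-trioate (exocyclic 16(17)-alkene, C13–H) | C[C@]1(C(=O)OCc5ccccc5)[C@H]2[C@H](C(=O)OCc5ccccc5)[C@@]34C[C@@H](CC[C@H]3[C@]2(C(=O)OCc5ccccc5)CC[C@@H]1OC(=O)OCc5ccccc5)C(=C)C4
F2 | step 14 | 15-ene isomer of F1 (C15=C16, methyl on C16) | C[C@]1(C(=O)OCc5ccccc5)[C@H]2[C@H](C(=O)OCc5ccccc5)[C@@]34C[C@@H](CC[C@H]3[C@]2(C(=O)OCc5ccccc5)CC[C@@H]1OC(=O)OCc5ccccc5)C(C)=C4
F3 | step 12 | 13-endo-alcohol (C13 epimer of 23) | C[C@]1(C(=O)OCc5ccccc5)[C@H]2[C@H](C(=O)OCc5ccccc5)[C@@]34C[C@@H](O)[C@@](C)(CC[C@H]3[C@]2(C(=O)OCc5ccccc5)CC[C@@H]1OC(=O)OCc5ccccc5)C4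
F4 | step 12 | 13-endo-triflate | C[C@]1(C(=O)OCc5ccccc5)[C@H]2[C@H](C(=O)OCc5ccccc5)[C@@]34C[C@@H](OS(=O)(=O)C(F)(F)F)[C@@](C)(CC[C@H]3[C@]2(C(=O)OCc5ccccc5)CC[C@@H]1OC(=O)OCc5ccccc5)C4
F5 | step 2 | 3β,13-dihydroxy-20-norgibberella-1(10),16-diene-7,19-dioic acid | C[C@]1(C(=O)O)[C@H]2[C@H](C(=O)O)[C@@]34C[C@@](O)(CC[C@H]3C2=CC[C@@H]1O)C(=C)C4
F6 | step 2 | 1β-iodo-3β,13-dihydroxy 19,10-lactone 7-acid (16-ene) | C[C@]1(C(=O)O5)[C@H]2[C@H](C(=O)O)[C@@]34C[C@@](O)(CC[C@H]3[C@]25[C@H](I)C[C@@H]1O)C(=C)C4
F7 | step 2 | benzyl ester of F6 | C[C@]1(C(=O)O5)[C@H]2[C@H](C(=O)OCc6ccccc6)[C@@]34C[C@@](O)(CC[C@H]3[C@]25[C@H](I)C[C@@H]1O)C(=C)C4
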